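## Structural features

The target is a 2,3-trans flavanonol 3-methyl ether: a chroman-4-one in which the 5,6,7-trimethoxylated benzo ring A is fused through C4a–C8a to the pyranone ring C (O1, C2, C3, C4), and ring B, a 2',5'-dihydroxy-4'-methoxyphenyl unit, is bonded to C2. The only stereocentres are the adjacent C2 (R, benzylic, bound to O1) and C3 (R, methoxy-bearing, α to the C4 ketone), with aryl and methoxy trans and both equatorial. C3–H is acidic and O1 is a β-aryloxide leaving group, so base can epimerise C3 or open ring C to a chalcone-type enone, which erases C2 as well; the same unit is easily dehydrogenated to a flavonol. The C2–O1 bond is an ionisable benzylic ether because ring B carries oxygen ortho and para to C2, and the free hydroquinone is sensitive to air. Of the six aryl oxygens only those at C2' and C5' are unmethylated, so these two must be masked throughout and O3 must be methylated selectively. The real difficulty is to fix the absolute configuration of an ionisable C2 and to place a trans methoxy group on C3 without letting base act on the finished α-methoxy ketone. The key step uses the fact that C3 and C4 are neighbouring oxygen-bearing carbons of ring C. They can be carried as an alkene made by joining a vinyl group on C4a of ring A to a vinyl group on C2 (O1 already links C8a to C2), and the C2 aryl group then directs oxygen to the opposite face of C3=C4.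

## Logic of the disconnections

17 ⇒ 16. The two O–CH2Ph bonds on ring B are cut. The free hydroquinone is the most air-sensitive function and should appear only at the end. The gain is that every earlier compound carries inert ethers. The forward step must remove two benzyl groups without reducing the C4 ketone or the benzylic C2–O1 bond, which calls for neutral hydrogenolysis stopped at full conversion.

16 ⇒ 15. The C4 carbonyl is traced back to a C4 carbinol. With a carbinol at C4, C3–H is not acidic and ring C cannot open, so the preceding steps may use basic or nucleophilic reagents. The forward oxidation must be non-basic and must not epimerise C3.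

15 ⇒ 13. The O3–CH3 bond is cut. Methylating at the diol stage avoids alkylating a base-labile α-hydroxy ketone. The gain is a symmetrical-looking cis-diol that comes from one reaction. The forward step must tell O3 from O4.

13 ⇒ 12. The C3–O and C4–O bonds are cut together. Both oxygens and the C3 configuration then come from one syn addition to an alkene. Two stereocentres disappear. The forward step must add to the face of C3=C4 opposite the C2 aryl group.

12 ⇒ 11. The C3=C4 bond is cut by retro-metathesis. Ring C opens to an aryl allyl ether with two terminal vinyl groups and a single stereocentre. The forward closure must be neutral and must not isomerise or ionise the allylic ether.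

11 ⇒ 7 + 10. The O1–C2 bond is cut. This is the convergent point: it separates the ring-A and ring-B halves and traces the only stereocentre to a catalyst-controlled allylic substitution. The forward step must attack the aryl-bearing allyl terminus, at oxygen and not carbon, with high face selectivity, and must not re-ionise the product.

10 ⇒ 9 ⇒ 8. The exocyclic C=CH2 bond is cut to an aldehyde, then the aryl–CHO bond is cut. The two ortho positions of 8 are equivalent, so formylation can give only one product. The forward olefination must tolerate a free phenol.

7 ⇒ 6 ⇒ 5 ⇒ 4. The carbonate O–C(=O) bond is cut, the allylic alcohol is traced to an ester, and the Cα=Cβ bond is cut to an aldehyde. This reduces the allyl electrophile to a benzaldehyde. The forward steps must give the E alkene and handle an easily ionised cinnamyl carbonate gently.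

4 ⇒ 2 ⇒ 1. The aryl–CHO bond and then the two O–benzyl bonds are cut. The forward formylation must go para to the methoxy group, which is the electronically and sterically preferred position.

## Other disconnections considered

Alternative 1: The cut removes ring B altogether. C5'–C6', C1'–C2' and C2'–C3' are disconnected, leaving the alkyne (2R,3R)-2-ethynyl-3,5,6,7-tetramethoxy-2,3-dihydro-4H-chromen-4-one A2, the alkenylcarbene complex pentacarbonyl[(benzyloxy)(1-methoxyethenyl)methylidene]chromium A3 and one carbonyl ligand of A3. In the forward Dötz benzannulation A2 and A3 are warmed in an ether solvent. Alkyne insertion, carbonyl insertion and electrocyclisation would give the monobenzyl hydroquinone (2R,3R)-2-[5-(benzyloxy)-2-hydroxy-4-methoxyphenyl]-3,5,6,7-tetramethoxy-2,3-dihydro-4H-chromen-4-one A1, one hydrogenolysis from 17.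
- In favour: it forms three C–C bonds and a ring in one operation, against one bond for the metathesis, so on bonds formed per step it is the better plan. The para-dioxygen pattern of ring B arises directly, with the two oxygens already differentiated. Until ring B exists, C2 is propargylic and not benzylic to a trioxygenated arene, so it is less prone to ionise than in 11 to 13; this is also a point in its favour.
- Against: all stereochemistry must already reside in A2, and no short catalytic asymmetric entry to a 2-alkynyl-3-alkoxychromanone is evident. The small ethynyl group would direct an oxygenation at C3 less well than the aryl group of 12. A2 carries the enolisable, ring-opening-prone ketone through a thermal step. A3 is a sensitive, stoichiometric zerovalent chromium reagent. The arene is released as a Cr(CO)3 complex, and its oxidative removal would take place beside a very oxidisable hydroquinone monoether.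
- Comparison: on structure the alternative is more convergent in the last bond-forming event but pushes the stereochemical problem onto a less biased substrate. On mechanism both key steps are neutral metal-carbene processes and are equal in mildness towards C2 and C3. On step economy the chosen plan should be shorter overall and uses only catalytic metal.

Alternative 2: The cut is O1–C8a. The precursor is the open-chain anti aldol ketone (2R,3R)-3-[2,5-bis(benzyloxy)-4-methoxyphenyl]-3-hydroxy-1-(3-hydroxy-2,4-dimethoxyphenyl)-2-methoxypropan-1-one A5. In the forward step PhI(OAc)2 oxidises the phenol of A5, the benzylic hydroxyl adds to the para carbon, and tautomerisation restores the arene to give (2R,3R)-2-[2,5-bis(benzyloxy)-4-methoxyphenyl]-6-hydroxy-3,5,7-trimethoxy-2,3-dihydro-4H-chromen-4-one A4. A4 still needs O-methylation at C6 and hydrogenolysis.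
- In favour: the aryl C–O bond is made at an unfunctionalised C–H. Both stereocentres would come from one acyclic aldol addition to 4 with the C3 methoxy group already in place, so no late differentiation of O3 and O4 is needed; on this point it is better than the chosen plan. On paper it is also the shorter sequence.
- Against: A4 is a para-alkoxyphenol and is more easily oxidised than A5, so the reaction would have to stop at a product that the oxidant prefers, with quinone formation and loss of the new bond as the likely leak. The phenol of A5 is flanked by two methoxy groups, so ipso attack to an ortho-quinone monoketal competes. Ring B and the electron-rich benzylic carbinol are further sites of oxidation or fragmentation. A5 is a β-hydroxy ketone open to retro-aldol cleavage. The final phenol methylation must be done on the base-labile α-methoxy ketone.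
- Comparison: on structure both plans close ring C and differ only in which bond is last. On mechanism an oxidative cationic closure on a molecule with three oxidisable arenes is less secure than a neutral metathesis that leaves the weak C2–O1 bond alone. On step economy the alternative is ahead if each step works.

Alternative 3: The cut takes O1–C8a and C4a–C4 together. The partners are methyl (2R,3R)-3-[2,5-bis(benzyloxy)-4-methoxyphenyl]-3-hydroxy-2-methoxypropanoate A7 and 3,4,5-trimethoxy-2-(trimethylsilyl)phenyl trifluoromethanesulfonate A8. In the forward step CsF generates the aryne from A8, the alkoxide of A7 adds at the aryne carbon remote from the flanking methoxy group, and the aryl anion closes onto the ester to give (2R,3R)-2-[2,5-bis(benzyloxy)-4-methoxyphenyl]-3,5,6,7-tetramethoxy-2,3-dihydro-4H-chromen-4-one A6, which is identical with 16.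
- In favour: two bonds and ring C form in one step. The regiochemistry predicted by the methoxy group next to the triple bond is the one required. A6 is one hydrogenolysis from 17, so the end-game is shorter than in the chosen plan. No oxidation is ever carried out on the electron-rich arenes. On convergence and on step count after the key step it is the better plan.
- Against: the aryl anion must acylate faster than it is protonated by the acidic C2–H of the ester or by a second alcohol, otherwise only an aryl ether forms. The aldolate of A7 can revert by retro-aldol under fluoride and scramble both stereocentres. The reaction type is established mainly for phenolic nucleophiles, not for secondary alkoxides. A6 itself is exposed to basic fluoride. A8 needs several steps from 8, more than ring A needs in the chosen plan.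
- Comparison: on structure it forms two skeletal bonds against one. On mechanism an anionic cascade on base-labile stereocentres is the weaker choice than a neutral metathesis. On step economy it is at least equal and probably better if the annulation is efficient.

Key step: step 9

Assumption on the chemistry: the (Sa,Sc,Sc) antipode of the phosphoramidite is taken to give the (S) ether 11; should the sense of induction prove opposite, the (Ra,Rc,Rc) ligand is used with no other change.

Remark on descriptors: C2 is S in 11 and 12 and R from 13 onwards although its spatial arrangement never changes, because C3 outranks the ring-B carbon once it bears oxygen.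

Remark on design: 11 is assembled directly from the vinylphenol 10, so that the ionisable ether is formed immediately before ring closure and never meets a phosphorus ylide. O3 is methylated before the ketone exists.

## Route

Step 1
Reactants: 1 2-methoxybenzene-1,4-diol (2-methoxyhydroquinone)
Product: 2 1,4-bis(benzyloxy)-2-methoxybenzene
Conditions: BnBr, K2CO3, DMF, 60 °C, N2
Reagents that add atoms: benzyl bromide, BrCc1ccccc1
Why: Williamson etherification of both phenols, run under nitrogen because 1 is air-sensitive; benzyl ethers should survive every later step and leave together under neutral hydrogenolysis.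

Step 2
Reactants: 2 1,4-bis(benzyloxy)-2-methoxybenzene
Product: 4 2,5-bis(benzyloxy)-4-methoxybenzaldehyde, via aryl iminium chloride 3 (not isolated)
Conditions: POCl3, DMF, 0 → 70 °C; then H2O, 0 °C → rt
Reagents that add atoms: N,N-dimethylformamide, CN(C)C=O; water, O
Why: Vilsmeier–Haack formylation; the chloroiminium ion should attack the position para to the methoxy group and ortho to one benzyloxy group, the most activated site that is not flanked by two alkoxy groups, and the iminium salt 3 is hydrolysed on aqueous work-up.

Step 3
Reactants: 4 2,5-bis(benzyloxy)-4-methoxybenzaldehyde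
Product: 5 ethyl (2E)-3-[2,5-bis(benzyloxy)-4-methoxyphenyl]prop-2-enoate
Conditions: Ph3P=CHCO2Et, toluene, 90 °C
Reagents that add atoms: ethyl (triphenyl-λ5-phosphanylidene)acetate, CCOC(=O)C=P(c1ccccc1)(c1ccccc1)c1ccccc1
Why: Wittig olefination with a stabilised ylide, which should give the E cinnamate without added base; heating compensates for the electron-rich, ortho-substituted aldehyde.

Step 4
Reactants: 5 ethyl (2E)-3-[2,5-bis(benzyloxy)-4-methoxyphenyl]prop-2-enoate
Product: 6 (2E)-3-[2,5-bis(benzyloxy)-4-methoxyphenyl]prop-2-en-1-ol
Conditions: i-Bu2AlH, CH2Cl2, −78 °C; aq. potassium sodium tartrate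
Reagents that add atoms: none
Why: 1,2-Reduction of the conjugated ester by an aluminium hydride at low temperature should give the allylic alcohol and leave the alkene and the benzyl ethers untouched.

Step 5
Reactants: 6 (2E)-3-[2,5-bis(benzyloxy)-4-methoxyphenyl]prop-2-en-1-ol
Product: 7 (2E)-3-[2,5-bis(benzyloxy)-4-methoxyphenyl]prop-2-en-1-yl methyl carbonate
Conditions: ClCO2Me, pyridine, CH2Cl2, 0 °C
Reagents that add atoms: methyl chloroformate, COC(=O)Cl
Why: Acylation of the primary allylic alcohol gives the methyl carbonate, the usual leaving group for iridium-catalysed allylic substitution; the electron-rich cinnamyl carbonate ionises easily, so it is kept cold, purified on base-washed silica and used promptly.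

Step 6
Reactants: 8 3,4,5-trimethoxyphenol
Product: 9 2-hydroxy-4,5,6-trimethoxybenzaldehyde
Conditions: (CH2O)n, MgCl2, Et3N, MeCN, reflux; then 1 M HCl
Reagents that add atoms: paraformaldehyde (formaldehyde), C=O
Why: Magnesium-mediated ortho-formylation of a phenol (Casnati–Skattebøl type): the magnesium phenoxide delivers formaldehyde to the ortho carbon and a second formaldehyde oxidises the benzylic alkoxide by hydride transfer; the two ortho positions of 8 are equivalent, so one regioisomer is possible.

Step 7
Reactants: 9 2-hydroxy-4,5,6-trimethoxybenzaldehyde
Product: 10 2-ethenyl-3,4,5-trimethoxyphenol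
Conditions: Ph3PCH3Br (2.5 equiv), KOt-Bu (2.4 equiv), THF, 0 °C → rt
Reagents that add atoms: methyltriphenylphosphonium bromide, C[P+](c1ccccc1)(c1ccccc1)c1ccccc1.[Br-]
Why: Wittig methylenation of a salicylaldehyde with excess ylide, the first equivalent being spent on the phenol; 10 is kept cold and used at once because electron-rich vinylphenols oligomerise.

Step 8
Reactants: 7 (2E)-3-[2,5-bis(benzyloxy)-4-methoxyphenyl]prop-2-en-1-yl methyl carbonate; 10 2-ethenyl-3,4,5-trimethoxyphenol
Product: 11 1-({(1S)-1-[2,5-bis(benzyloxy)-4-methoxyphenyl]prop-2-en-1-yl}oxy)-2-ethenyl-3,4,5-trimethoxybenzene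
Conditions: [Ir(cod)Cl]2 (2 mol%), (Sa,Sc,Sc)-binaphthyl N,N-bis[1-(2-methoxyphenyl)ethyl]phosphoramidite (4 mol%), 1,5,7-triazabicyclo[4.4.0]dec-5-ene (8 mol%), THF, rt
Reagents that add atoms: none
Why: Iridium-catalysed asymmetric allylic etherification: the cyclometallated iridium phosphoramidite ionises the carbonate to an allyl complex and the phenoxide should attack the aryl-bearing terminus, giving the branched ether and setting C2 (S) under ligand control. The ligand with 2-methoxyphenyl arms is chosen because it accommodates ortho-substituted aryl groups, and the methoxide released from the carbonate regenerates the phenoxide, so no stoichiometric base is needed.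

Step 9
Reactants: 11 1-({(1S)-1-[2,5-bis(benzyloxy)-4-methoxyphenyl]prop-2-en-1-yl}oxy)-2-ethenyl-3,4,5-trimethoxybenzene
Product: 12 (2S)-2-[2,5-bis(benzyloxy)-4-methoxyphenyl]-5,6,7-trimethoxy-2H-chromene
Conditions: second-generation Grubbs catalyst, (H2IMes)(PCy3)Cl2Ru=CHPh (5 mol%), 1,4-benzoquinone (10 mol%), CH2Cl2 (0.01 M), rt → 35 °C
Reagents that add atoms: none
Why: Ring-closing olefin metathesis of a 2-vinylaryl allyl ether, the established entry to 2H-chromenes. The ruthenium benzylidene should initiate on the monosubstituted allylic vinyl group, the new alkylidene adds across the styrene vinyl group on ring A in a [2+2] step, and cycloreversion of the ruthenacyclobutane releases C3=C4 and, over the cycle, ethene. Ring C closes as a six-membered ring with an endocyclic cis alkene; closure is favoured because O1 and the vinyl group are ortho on ring A and the branched C2 carbon turns one alkene towards the other, and it is driven by loss of ethene. No stereocentre is formed, and C2 should keep its S configuration because the carbene chemistry takes place away from it in a neutral medium. The step needs ring closure over intermolecular metathesis, which high dilution secures. It also needs metathesis over migration of the allylic double bond to an enol ether, which ambient temperature, short reaction time and 1,4-benzoquinone as a scavenger of ruthenium hydrides secure. Ionisation of the C2–O1 bond, which ring B favours, is avoided because no Brønsted or Lewis acid is present. The methoxy group ortho to the styrene slows the approach of the carbene but should not prevent it.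

Step 10
Reactants: 12 (2S)-2-[2,5-bis(benzyloxy)-4-methoxyphenyl]-5,6,7-trimethoxy-2H-chromene
Product: 13 (2R,3S,4S)-2-[2,5-bis(benzyloxy)-4-methoxyphenyl]-5,6,7-trimethoxy-3,4-dihydro-2H-chromene-3,4-diol
Conditions: OsO4 (2.5 mol%), N-methylmorpholine N-oxide, acetone/H2O, 0 °C → rt; then aq. Na2SO3
Reagents that add atoms: osmium tetroxide (catalytic oxygen carrier), O=[Os](=O)(=O)=O; N-methylmorpholine N-oxide, C[N+]1([O-])CCOCC1; water, O
Why: Upjohn dihydroxylation; OsO4 should add syn to C3=C4 on the face opposite the C2 aryl group, which sets C3 (S) and C4 (S) as the 2,3-trans-3,4-cis diol by substrate control. The electron-rich styrenic alkene reacts fast, and the arenes and benzyl ethers are inert.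

Step 11
Reactants: 13 (2R,3S,4S)-2-[2,5-bis(benzyloxy)-4-methoxyphenyl]-5,6,7-trimethoxy-3,4-dihydro-2H-chromene-3,4-diol
Product: 15 (2R,3S,4S)-2-[2,5-bis(benzyloxy)-4-methoxyphenyl]-3,5,6,7-tetramethoxy-3,4-dihydro-2H-chromen-4-ol, via dibutylstannylene acetal 14 (not isolated)
Conditions: Bu2SnO, toluene, reflux (−H2O); then MeI, CsF, DMF, rt
Reagents that add atoms: iodomethane, CI; dibutyltin oxide (tin bridge of 14 only), CCCC[Sn](=O)CCCC
Why: Stannylene-acetal-directed mono-alkylation of a cis-diol: the tin acetal activates the equatorial O3, while the axial, benzylic O4 is shielded by the peri methoxy group at C5, so fluoride-assisted reaction with MeI should methylate O3 only. No enolisable ketone is present yet and no stereocentre is touched.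

Step 12
Reactants: 15 (2R,3S,4S)-2-[2,5-bis(benzyloxy)-4-methoxyphenyl]-3,5,6,7-tetramethoxy-3,4-dihydro-2H-chromen-4-ol
Product: 16 (2R,3R)-2-[2,5-bis(benzyloxy)-4-methoxyphenyl]-3,5,6,7-tetramethoxy-2,3-dihydro-4H-chromen-4-one
Conditions: Dess–Martin periodinane, pyridine, CH2Cl2, 0 °C → rt
Reagents that add atoms: none
Why: Dess–Martin oxidation of the one remaining secondary alcohol gives the C4 ketone; with O3 already methylated there is no competing hydroxyl and no diol to cleave, and the buffered, near-neutral medium should not enolise C3, whose trans arrangement is in any case the more stable one.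

Step 13
Reactants: 16 (2R,3R)-2-[2,5-bis(benzyloxy)-4-methoxyphenyl]-3,5,6,7-tetramethoxy-2,3-dihydro-4H-chromen-4-one
Product: 17 (2R,3R)-2-(2,5-dihydroxy-4-methoxyphenyl)-3,5,6,7-tetramethoxy-2,3-dihydro-4H-chromen-4-one
Conditions: H2 (1 atm), Pd/C, EtOAc, rt
Reagents that add atoms: none
Why: Hydrogenolysis of the two aryl benzyl ethers under neutral conditions; the aryl ketone and the C2–O1 bond are reduced much more slowly, so the reaction is stopped when 16 is consumed, and the hydroquinone is handled under argon.

## Compound list

1 | 2-methoxybenzene-1,4-diol | COc1cc(O)ccc1O | starting material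
2 | 1,4-bis(benzyloxy)-2-methoxybenzene | COc1cc(OCc2ccccc2)ccc1OCc1ccccc1 | intermediate
3 | {[2,5-bis(benzyloxy)-4-methoxyphenyl]methylidene}dimethyliminium chloride (not isolated) | COc1cc(OCc2ccccc2)c(C=[N+](C)C)cc1OCc1ccccc1.[Cl-] | intermediate
4 | 2,5-bis(benzyloxy)-4-methoxybenzaldehyde | COc1cc(OCc2ccccc2)c(C=O)cc1OCc1ccccc1 | intermediate
5 | ethyl (2E)-3-[2,5-bis(benzyloxy)-4-methoxyphenyl]prop-2-enoate | CCOC(=O)/C=C/c1cc(OCc2ccccc2)c(OC)cc1OCc1ccccc1 | intermediate
6 | (2E)-3-[2,5-bis(benzyloxy)-4-methoxyphenyl]prop-2-en-1-ol | OC/C=C/c1cc(OCc2ccccc2)c(OC)cc1OCc1ccccc1 | intermediate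
7 | (2E)-3-[2,5-bis(benzyloxy)-4-methoxyphenyl]prop-2-en-1-yl methyl carbonate | COC(=O)OC/C=C/c1cc(OCc2ccccc2)c(OC)cc1OCc1ccccc1 | intermediate
8 | 3,4,5-trimethoxyphenol | COc1cc(O)cc(OC)c1OC | starting material
9 | 2-hydroxy-4,5,6-trimethoxybenzaldehyde | COc1cc(O)c(C=O)c(OC)c1OC | intermediate
10 | 2-ethenyl-3,4,5-trimethoxyphenol | COc1cc(O)c(C=C)c(OC)c1OC | intermediate
11 | 1-({(1S)-1-[2,5-bis(benzyloxy)-4-methoxyphenyl]prop-2-en-1-yl}oxy)-2-ethenyl-3,4,5-trimethoxybenzene | COc1cc(OCc2ccccc2)c(cc1OCc1ccccc1)[C@H](C=C)Oc1cc(OC)c(OC)c(OC)c1C=C | intermediate
12 | (2S)-2-[2,5-bis(benzyloxy)-4-methoxyphenyl]-5,6,7-trimethoxy-2H-chromene | COc1cc(OCc2ccccc2)c(cc1OCc1ccccc1)[C@H]1Oc2cc(OC)c(OC)c(OC)c2C=C1 | intermediate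
13 | (2R,3S,4S)-2-[2,5-bis(benzyloxy)-4-methoxyphenyl]-5,6,7-trimethoxy-3,4-dihydro-2H-chromene-3,4-diol | COc1cc(OCc2ccccc2)c(cc1OCc1ccccc1)[C@H]1Oc2cc(OC)c(OC)c(OC)c2[C@H](O)[C@@H]1O | intermediate
14 | 3,4-O-dibutylstannylene acetal of 13, configuration at C2, C3 and C4 as in 13 (not isolated) | COc1cc(OCc2ccccc2)c(cc1OCc1ccccc1)[C@H]1Oc2cc(OC)c(OC)c(OC)c2[C@@H]3O[Sn](CCCC)(CCCC)O[C@H]13 | intermediate
15 | (2R,3S,4S)-2-[2,5-bis(benzyloxy)-4-methoxyphenyl]-3,5,6,7-tetramethoxy-3,4-dihydro-2H-chromen-4-ol | COc1cc(OCc2ccccc2)c(cc1OCc1ccccc1)[C@H]1Oc2cc(OC)c(OC)c(OC)c2[C@H](O)[C@@H]1OC | intermediate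
16 | (2R,3R)-2-[2,5-bis(benzyloxy)-4-methoxyphenyl]-3,5,6,7-tetramethoxy-2,3-dihydro-4H-chromen-4-one | COc1cc(OCc2ccccc2)c(cc1OCc1ccccc1)[C@H]1Oc2cc(OC)c(OC)c(OC)c2C(=O)[C@@H]1OC | intermediate
17 | (2R,3R)-2-(2,5-dihydroxy-4-methoxyphenyl)-3,5,6,7-tetramethoxy-2,3-dihydro-4H-chromen-4-one | COc1cc(O)c([C@H]2Oc3cc(OC)c(OC)c(OC)c3C(=O)[C@@H]2OC)cc1O | target

## Step count and least certain steps

Total: 13 steps. Longest linear sequence: 11 steps (steps 1 to 5 and 8 to 13, from 1 to 17).

**Step 9 (key step).** The most likely failure is migration of the allylic double bond by ruthenium hydrides before ring closure, which would lead on to a ring-contracted product with loss of propene. Slow ionisation of the C2–O1 bond during a long reaction, which would erode the configuration, is the second concern. Both arise because the ether is allylic, benzylic and attached to a donor-rich ring.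

Fallback: ring C is closed at O1–C2 instead, with C3=C4 already in place from an aldol condensation. The fallback sets out from 8 and 4 and comes back to the route at 12. Friedel–Crafts acetylation of 8 (AcOH, BF3·OEt2) would give 1-(2-hydroxy-4,5,6-trimethoxyphenyl)ethan-1-one F1. Claisen–Schmidt condensation of F1 with 4 (KOH, EtOH) would give (2E)-3-[2,5-bis(benzyloxy)-4-methoxyphenyl]-1-(2-hydroxy-4,5,6-trimethoxyphenyl)prop-2-en-1-one F2. Luche reduction (NaBH4, CeCl3·7H2O, MeOH, −20 °C) would give the racemic allylic alcohol 2-{(2E)-3-[2,5-bis(benzyloxy)-4-methoxyphenyl]-1-hydroxyprop-2-en-1-yl}-3,4,5-trimethoxyphenol F3, used crude. A chiral binaphthol-derived N-triflylphosphoramide would then ionise F3 to a 1,3-diarylallyl cation held in a chiral ion pair, and the phenol closes onto the ring-B terminus to give 12. The uncatalysed cyclisation of F3 is the weak point of this fallback.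

**Step 8.** The likely failures are attack at the unsubstituted allyl terminus or at carbon, low face selectivity caused by the ortho-benzyloxy group, and iridium-catalysed re-ionisation of the branched ether, which would erode both regio- and enantiopurity. All stem from the very electron-rich allyl fragment.

Fallback: C2 is set by aminocatalysis instead of by an allyl-metal intermediate. The fallback sets out from 6 and 9 and comes back at 12. Oxidation of 6 with MnO2 (CH2Cl2, rt) would give (2E)-3-[2,5-bis(benzyloxy)-4-methoxyphenyl]prop-2-enal F4. Condensation of F4 with 9 under (S)-α,α-diphenylprolinol trimethylsilyl ether and 2-nitrobenzoic acid in toluene would proceed by oxa-Michael addition of the phenol to the iminium ion, intramolecular aldol reaction and dehydration. This would give (2R)-2-[2,5-bis(benzyloxy)-4-methoxyphenyl]-5,6,7-trimethoxy-2H-chromene-3-carbaldehyde F5; the antipodal catalyst is used if the facial sense proves opposite. Decarbonylation of F5 with stoichiometric RhCl(PPh3)3 in hot toluene would remove the formyl group and give 12.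

**Step 11.** The likely failures are methylation at O4 or at both oxygens, or solvolysis at the benzylic C4 carbinol while the tin acetal is formed, since the regiochemical preference rests on analogy with cis-diols of other ring systems.

Fallback: the order of oxidation and methylation is reversed. The fallback sets out from 13 and comes back at 16. DDQ (dioxane, rt) should oxidise only the C4 carbinol, which is benzylic to ring A and conjugated with three oxygen donors. This would give (2R,3R)-2-[2,5-bis(benzyloxy)-4-methoxyphenyl]-3-hydroxy-5,6,7-trimethoxy-2,3-dihydro-4H-chromen-4-one F6. Purdie methylation of F6 (MeI, Ag2O, CaSO4, dark, rt) would then give 16. This order is the second choice because a basic surface meets the enolisable ketone.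

**Step 7.** The likely failures are sluggish olefination of an aldehyde that is deactivated by the ortho phenoxide and flanked by two substituents, and oligomerisation of the electron-rich vinylphenol during isolation.

Fallback: the order of etherification and olefination is reversed. The fallback sets out from 9 and 7 and comes back at 11. The iridium-catalysed etherification of step 8 is run with 9 as the phenol and would give 2-({(1S)-1-[2,5-bis(benzyloxy)-4-methoxyphenyl]prop-2-en-1-yl}oxy)-4,5,6-trimethoxybenzaldehyde F7. Wittig methylenation of F7 (Ph3PCH3Br, KOt-Bu, THF, 0 °C) would give 11. The price is a less nucleophilic phenoxide and a product ether with a better leaving group.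

## Further compounds

F1 | step 9 | 1-(2-hydroxy-4,5,6-trimethoxyphenyl)ethan-1-one | CC(=O)c1c(O)cc(OC)c(OC)c1OC
F2 | step 9 | (2E)-3-[2,5-bis(benzyloxy)-4-methoxyphenyl]-1-(2-hydroxy-4,5,6-trimethoxyphenyl)prop-2-en-1-one | COc1cc(O)c(C(=O)/C=C/c2cc(OCc3ccccc3)c(OC)cc2OCc2ccccc2)c(OC)c1OC
F3 | step 9 | 2-{(2E)-3-[2,5-bis(benzyloxy)-4-methoxyphenyl]-1-hydroxyprop-2-en-1-yl}-3,4,5-trimethoxyphenol (racemic) | COc1cc(O)c(C(O)/C=C/c2cc(OCc3ccccc3)c(OC)cc2OCc2ccccc2)c(OC)c1OC
F4 | step 8 | (2E)-3-[2,5-bis(benzyloxy)-4-methoxyphenyl]prop-2-enal | O=C/C=C/c1cc(OCc2ccccc2)c(OC)cc1OCc1ccccc1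
F5 | step 8 | (2R)-2-[2,5-bis(benzyloxy)-4-methoxyphenyl]-5,6,7-trimethoxy-2H-chromene-3-carbaldehyde | COc1cc(OCc2ccccc2)c(cc1OCc1ccccc1)[C@H]1Oc2cc(OC)c(OC)c(OC)c2C=C1C=O
F6 | step 11 | (2R,3R)-2-[2,5-bis(benzyloxy)-4-methoxyphenyl]-3-hydroxy-5,6,7-trimethoxy-2,3-dihydro-4H-chromen-4-one | COc1cc(OCc2ccccc2)c(cc1OCc1ccccc1)[C@H]1Oc2cc(OC)c(OC)c(OC)c2C(=O)[C@@H]1O
F7 | step 7 | 2-({(1S)-1-[2,5-bis(benzyloxy)-4-methoxyphenyl]prop-2-en-1-yl}oxy)-4,5,6-trimethoxybenzaldehyde | COc1cc(OCc2ccccc2)c(cc1OCc1ccccc1)[C@H](C=C)Oc1cc(OC)c(OC)c(OC)c1C=O
A1 | alternative 1 | (2R,3R)-2-[5-(benzyloxy)-2-hydroxy-4-methoxyphenyl]-3,5,6,7-tetramethoxy-2,3-dihydro-4H-chromen-4-one | COc1cc(O)c(cc1OCc1ccccc1)[C@H]1Oc2cc(OC)c(OC)c(OC)c2C(=O)[C@@H]1OC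
A2 | alternative 1 | (2R,3R)-2-ethynyl-3,5,6,7-tetramethoxy-2,3-dihydro-4H-chromen-4-one | C#C[C@H]1Oc2cc(OC)c(OC)c(OC)c2C(=O)[C@@H]1OC
A3 | alternative 1 | pentacarbonyl[(benzyloxy)(1-methoxyethenyl)methylidene]chromium | COC(=C)C(OCc1ccccc1)=[Cr](=C=O)(=C=O)(=C=O)(=C=O)=C=O
A4 | alternative 2 | (2R,3R)-2-[2,5-bis(benzyloxy)-4-methoxyphenyl]-6-hydroxy-3,5,7-trimethoxy-2,3-dihydro-4H-chromen-4-one | COc1cc(OCc2ccccc2)c(cc1OCc1ccccc1)[C@H]1Oc2cc(OC)c(O)c(OC)c2C(=O)[C@@H]1OC
A5 | alternative 2 | (2R,3R)-3-[2,5-bis(benzyloxy)-4-methoxyphenyl]-3-hydroxy-1-(3-hydroxy-2,4-dimethoxyphenyl)-2-methoxypropan-1-one | COc1cc(OCc2ccccc2)c(cc1OCc1ccccc1)[C@@H](O)[C@@H](OC)C(=O)c1ccc(OC)c(O)c1OC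
A6 | alternative 3 | (2R,3R)-2-[2,5-bis(benzyloxy)-4-methoxyphenyl]-3,5,6,7-tetramethoxy-2,3-dihydro-4H-chromen-4-one (identical with 16) | COc1cc(OCc2ccccc2)c(cc1OCc1ccccc1)[C@H]1Oc2cc(OC)c(OC)c(OC)c2C(=O)[C@@H]1OC
A7 | alternative 3 | methyl (2R,3R)-3-[2,5-bis(benzyloxy)-4-methoxyphenyl]-3-hydroxy-2-methoxypropanoate | COc1cc(OCc2ccccc2)c(cc1OCc1ccccc1)[C@@H](O)[C@@H](OC)C(=O)OC
A8 | alternative 3 | 3,4,5-trimethoxy-2-(trimethylsilyl)phenyl trifluoromethanesulfonate | COc1cc(OS(=O)(=O)C(F)(F)F)c([Si](C)(C)C)c(OC)c1OC
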